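## Structural features

The target is an achiral, linear heptamer of benzene rings, lettered A to G from the 2,4,6-trihydroxyphenoxy end, joined only by six diaryl ether oxygens and carrying eighteen free phenolic hydroxyls; it has no stereocentre and no hindered axis, so no two stereocentres stand next to each other and nothing stereochemical has to be set. Ring A is bound through its C-1 and has hydroxyls on C-2, C-4 and C-6; rings B, D and F are 5-oxygenated pyrogallols (hydroxyls on C-1 and C-3, ether oxygen to the next ring on C-2, ether oxygen to the preceding ring on C-5); rings C and E are pentaoxygenated (ether to the preceding ring on C-1, hydrogen on C-2, hydroxyls on C-3 to C-5, ether to the following ring on C-6); ring G is a 3,4,5-trihydroxyphenyl group bound through its C-1. The six links therefore run from C-1 of ring A to C-5 of ring B, from C-2 of ring B to C-1 of ring C, from C-6 of ring C to C-5 of ring D, from C-2 of ring D to C-1 of ring E, from C-6 of ring E to C-5 of ring F and from C-2 of ring F to C-1 of ring G, and in each the oxygen is flanked by two oxygen substituents on the first-named ring while the carbon on the partner ring has at least one ortho hydrogen. The free polyphenol is sensitive to air, above all as a phenoxide, whereas the diaryl ether bonds are robust, so all eighteen hydroxyls are best carried as methyl ethers to the last step. The real difficulty is regiochemical and steric: deciding which oxygen of each polyoxygenated ring is arylated, and forming ethers at doubly flanked oxygens between electron-rich rings that have no built-in activation. The ring B–ring C and ring D–ring E pairs are the same two-ring unit, so one building block can serve twice. The key step exploits the surroundings of O-2 of ring F: it lies between O-1 and O-3 of that ring and is bound to C-1 of ring G, whose neighbours C-2 and C-6 carry hydrogen, so a carboxyl group on C-2 of ring G esterified to O-1 of ring F can deliver the O-2 phenoxide to C-1 of ring G through a seven-membered ring and then disappear by lactone opening and decarboxylation.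

## Logic of the disconnections

26 to 25: the eighteen O–H groups are traced back to O–CH3. A single small mask that tolerates aryllithiums, hot carbonate, peracid and copper turns every intermediate into an ordinary aryl ether. The demand on the forward step is exhaustive dealkylation without cleavage of the six aryl–O–aryl bonds.

25 to 24 and 15: the ether between C-6 of ring E and C-5 of ring F is cut on the ring F side. C-5 of ring F has hydrogen on both neighbours, so the halide partner is unhindered, and the cut divides seven rings into five and two, leaving the ring F–ring G ether in a small fragment. The forward step must arylate an oxygen flanked by an aryloxy and a methoxy group.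

24 to 22, and 21 to 19: the hydroxyls on C-6 of ring E and on C-6 of ring C are traced to formyl groups (aryl C–O from aryl C–C). A formyl group cannot act as a nucleophile in a copper coupling and is also the group that activates formation of the neighbouring ether. The forward step needs aryl rather than hydride migration in a peracid oxidation, without attack on the electron-rich rings.

22 to 21 and 17, and 19 to 18 and 17: the ethers from C-6 of ring C to C-5 of ring D and from C-1 of ring A to C-5 of ring B are cut on the side of rings D and B. Both carbons have two ortho hydrogens and the same substitution, so one bromide, 17, serves twice. The forward couplings must tolerate the aldehyde and engage di-ortho-substituted phenols.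

17 to 3 and 16: the ether from C-2 of ring B to C-1 of ring C (identical with the one from C-2 of ring D to C-1 of ring E) is cut on the ring C side. The formyl group on the neighbouring carbon makes this carbon an acceptor for nucleophilic aromatic substitution, so the doubly flanked oxygen can be the nucleophile, and 16 already carries the bromine needed later. The demand is an intermolecular substitution by a hindered phenoxide.

15 to 14 to 12: the methyl group on O-1 of ring F is removed, the hydrogen on C-2 of ring G is replaced by a carboxyl group, and this is joined to O-1 of ring F. Adding a lactone in the retrosynthetic sense makes the ring F–ring G ether part of a seven-membered ring. The forward steps are lactone hydrolysis and protodecarboxylation of an acid with oxygen on both ortho carbons and the para carbon, in the presence of an aryl bromide.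

12 to 11: the bond from O-2 of ring F to C-1 of ring G is cut inside the lactone. The ester tether decides which oxygen is arylated and makes up for the weak activation of the ring. The forward step needs the O-2 hydroxyl to be the only nucleophile and the ester to stay on O-1.

11 to 10 to 8 and 4: a 4-methoxybenzyl group is put back on O-2 of ring F and the ester C(=O)–O bond is cut. With O-2 blocked and O-3 methylated, only the O-1 hydroxyl can be acylated, so the ester position is set by construction. The blocking group must later come off without base.

8 to 6 to 5: the O-1 hydroxyl of ring F is traced to a formyl group and the benzylic C–O bond is cut. This reaches 5, in which the three contiguous positions are already differentiated (formyl for O-1, free hydroxyl for O-2, methoxy for O-3) and bromine sits on C-5.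

4 to 3 to 1: the carboxyl group is traced to the formyl group of 3, the aldehyde that also serves as the electrophile for 17, and the aryl–CHO bond is then cut to 2 and from there to 1. One metalation therefore supplies both arms of the route. The only two ring hydrogens of 1 are equivalent and lie between fluorine and methoxy, so there is no regiochemical question. The forward steps must keep 2 cold enough that it does not lose LiF and must oxidise the aldehyde without chlorinating the ring.

## Other disconnections considered

Alternative 1: All six ether bonds are cut at the doubly flanked carbon, and every hydroxyl of rings A to F that is ortho or para to such a carbon is traced to a formyl group.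
- Forward key step: the hexabenzyl dodecaaldehyde heptamer A2 is treated with excess mCPBA and all twelve aryl–CHO bonds become aryl formates in A1.
- In its favour: each ether would be formed by a largely unhindered phenoxide attacking a carbon activated by two formyl groups, so no copper is needed. The ether from C-2 of ring F to C-1 of ring G would need neither tether nor decarboxylation, which is better than the chosen plan for that bond. The end game (formate methanolysis, then hydrogenolysis of six benzyl ethers) is milder than an eighteen-fold BBr3 cleavage, also a point on which it is better.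
- Against it here: twelve Baeyer–Villiger events must all proceed with aryl migration on rings that each carry a second electron-withdrawing formyl group. Hydride migration to carboxylic acids in even a few of them would give mixtures that are very hard to separate. Aryloxy groups flanked by two formyl groups are themselves leaving groups, so ether exchange with later phenoxides could scramble the sequence. Each ring monomer holds both a nucleophilic hydroxyl and an activated halide and would need its own protecting scheme.
- Comparison: mechanistically these are the same two reactions that the chosen plan uses in steps 10, 12 and 14, but there they run one formyl group at a time on rings with three oxygen donors. Step counts on paper are similar. The chosen plan pays with three copper couplings and a harsher last step, and gains intermediates whose oxidation events are single and checkable.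

Alternative 2: Ring C is cut across two C–C bonds and traced to diisopropyl squarate A5.
- Forward key step: the racemic 4-hydroxy-4-(1-aryloxyvinyl)cyclobutenone A4 is heated; thermal four-electron ring opening, six-electron ring closure and tautomerisation would give the hydroquinone A3 (Moore rearrangement).
- In its favour: every oxygen of ring C is placed by construction, and the ether from C-2 of ring B to C-1 of ring C is carried in as an enol ether, so no coupling at a flanked oxygen is needed. The step is thermal and metal-free. On regiochemical certainty for ring C it is better than the chosen plan, which relies on an intermolecular substitution for this bond.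
- Against it here: A3 emerges with two free hydroxyls in a para relationship that must be told apart (one to be arylated by ring D, one to be capped) and that oxidise readily to a quinone. Making A4 requires metalation of an aryl vinyl ether at the vinylic carbon, next to a dimethoxyaryl ring that is itself prone to ortho-metalation. Three kinds of protecting group replace one. The sequence solves only ring C and would have to be repeated for ring E.
- Comparison: the pentaoxygenated ring costs about five operations here against two (steps 10 and 12) in the chosen plan, and all other ether bonds still need couplings. Structurally it is elegant for one ring, but in step economy it is the weaker plan for a heptamer with a repeating unit.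

Alternative 3: Both ether bonds of ring D are cut and the ring is introduced as the cationic complex A7, [CpRu(η6-2,5-dichloro-1,3-dimethoxybenzene)]PF6.
- Forward key step: in one pot the phenoxide of 21 would displace the open chloride (on C-5 of ring D), the phenoxide of the ring E–ring F–ring G trimer phenol A8 would displace the flanked chloride (on C-2 of ring D), and irradiation in MeCN would release the arene A6, which is the same compound as 25.
- In its favour: the disconnection is three rings plus one plus three, so its longest linear sequence would be shorter than that of the chosen plan, a point on which it is better. The cationic ruthenium unit activates even a dimethoxy-substituted chloroarene towards phenoxides near room temperature, gentler than hot copper couplings. The last step is the same BBr3 cleavage, so the two plans are equal there.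
- Against it here: the second substitution creates the most congested ether of the molecule (a chloride between two methoxy groups, attacked by a phenoxide that has an ortho aryloxy group). The order of the two displacements rests only on a steric difference. Ruthenium is used in stoichiometric amount. A8 needs its hydroxyl on C-1 of ring E, next to hydrogen, which is the opposite regiochemistry from the one the formyl-to-hydroxyl sequence delivers, so a second, different trimer synthesis is required and the problem of the ring F–ring G ether remains inside it.
- Comparison: the chosen plan is more linear but uses one bromide (17) twice and one reaction type for all three late couplings. Alternative 3 would need about the same total number of steps because its two trimers share little chemistry.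

Key step: step 7

Remark 1: the target has no stereogenic element, so no SMILES string below carries a stereodescriptor.
Remark 2: compounds 1, 5, 16 and 18 are assumed to be purchasable.
Remark 3: in the substrate of the key step, O-3 of ring F is carried as a methyl ether rather than as a free hydroxyl (one phenol only at ring closure, no oxidisable free catechol), and the ester is fixed on O-1 of ring F by blocking O-2 during acylation; the bond formed and the ring closed are those of the depsidone disconnection.

## Steps

Step 1
Reactants: 1 5-fluoro-1,2,3-trimethoxybenzene
Product: 3 6-fluoro-2,3,4-trimethoxybenzaldehyde, via aryllithium 2 (not isolated)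
Conditions: n-BuLi, THF, −78 °C; DMF, −78 °C to 0 °C; aq. HCl
Reagents that add atoms: N,N-dimethylformamide CN(C)C=O
Why: Directed ortho-lithiation followed by formylation with DMF (Bouveault-type); the two ring hydrogens of 1 are equivalent and each lies between fluorine and methoxy, so only 2 can form, at −78 °C it does not eliminate LiF, and the hemiaminal alkoxide persists until work-up so the aldehyde is not attacked a second time. One batch of 3 feeds both arms of the route (steps 2 and 10).

Step 2
Reactants: 3 6-fluoro-2,3,4-trimethoxybenzaldehyde
Product: 4 6-fluoro-2,3,4-trimethoxybenzoic acid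
Conditions: NaClO2, NaH2PO4, 2-methyl-2-butene, t-BuOH–H2O, rt
Reagents that add atoms: sodium chlorite [Na+].[O-]Cl=O
Why: Pinnick oxidation; chlorous acid adds to the aldehyde and the adduct fragments to the carboxylic acid and HOCl, which 2-methyl-2-butene traps before it can chlorinate the one free position of the electron-rich ring, while the mildly acidic buffer leaves the aryl fluoride and the methyl ethers untouched.

Step 3
Reactants: 5 5-bromo-2-hydroxy-3-methoxybenzaldehyde
Product: 6 5-bromo-3-methoxy-2-[(4-methoxybenzyl)oxy]benzaldehyde
Conditions: 4-methoxybenzyl chloride, K2CO3, DMF, 60 °C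
Reagents that add atoms: 4-methoxybenzyl chloride COc1ccc(CCl)cc1
Why: Williamson etherification of the phenol; the 4-methoxybenzyl group blocks the future O-2 of ring F, cannot migrate to a neighbouring oxygen, and is later removed by acid without harm to an aryl ester or an aryl bromide.

Step 4
Reactants: 6 5-bromo-3-methoxy-2-[(4-methoxybenzyl)oxy]benzaldehyde
Product: 8 5-bromo-3-methoxy-2-[(4-methoxybenzyl)oxy]phenol, via formate 7 (not isolated)
Conditions: mCPBA, CH2Cl2, 0 °C to rt; then K2CO3 (cat.), MeOH, rt
Reagents that add atoms: 3-chloroperoxybenzoic acid (mCPBA) OOC(=O)c1cccc(Cl)c1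
Why: Baeyer–Villiger oxidation of an ortho-alkoxybenzaldehyde; the alkoxy donor favours aryl migration in the Criegee intermediate, and the aryl formate 7 is methanolysed under mild base to the O-1 hydroxyl of ring F.

Step 5
Reactants: 4 6-fluoro-2,3,4-trimethoxybenzoic acid; 8 5-bromo-3-methoxy-2-[(4-methoxybenzyl)oxy]phenol
Product: 10 5-bromo-3-methoxy-2-[(4-methoxybenzyl)oxy]phenyl 6-fluoro-2,3,4-trimethoxybenzoate, via acid chloride 9 (not isolated)
Conditions: (COCl)2, DMF (cat.), CH2Cl2, 0 °C to rt, concentrate; then 8, Et3N, DMAP (cat.), CH2Cl2, 0 °C to rt
Reagents that add atoms: none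
Why: Acid chloride formation followed by DMAP-catalysed acylation of the only free hydroxyl of 8; the ester therefore sits on O-1 of ring F by construction and not by selection among several hydroxyls.

Step 6
Reactants: 10 5-bromo-3-methoxy-2-[(4-methoxybenzyl)oxy]phenyl 6-fluoro-2,3,4-trimethoxybenzoate
Product: 11 5-bromo-2-hydroxy-3-methoxyphenyl 6-fluoro-2,3,4-trimethoxybenzoate
Conditions: TFA, Et3SiH, CH2Cl2, 0 °C
Reagents that add atoms: none
Why: Acidolysis of the 4-methoxybenzyl ether with silane capture of the benzylic cation; the aryl ester, methyl ethers, fluoride and bromide are inert to TFA at 0 °C, and the acidic medium generates no phenoxide that could start acyl migration.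

Step 7
Reactants: 11 5-bromo-2-hydroxy-3-methoxyphenyl 6-fluoro-2,3,4-trimethoxybenzoate
Product: 12 8-bromo-1,2,3,6-tetramethoxy-11H-dibenzo[b,e][1,4]dioxepin-11-one (the depsidone lactone)
Conditions: Cs2CO3, dry DMSO (0.02 M), 70 °C, argon
Reagents that add atoms: none
Why: Cs2CO3 deprotonates the single free hydroxyl (O-2 of ring F), and the phenoxide adds to the fluorinated carbon ortho to the ester carbonyl (the future C-1 of ring G) to give a Meisenheimer anion stabilised by that carbonyl, which then expels fluoride; this addition–elimination forms the bond from O-2 of ring F to C-1 of ring G. The closest known reaction type is the base-mediated cyclisation of ortho-halo depsides to depsidones. One seven-membered dibenzo[1,4]dioxepinone ring closes; in the conjugate-addition picture, with the negative charge taken up by the carbonyl-bearing ring carbon that lies inside the new ring, the mode is formally 7-endo-trig, which is allowed, and the O–C(=O) tether holds the two reacting atoms in reach while high dilution suppresses intermolecular arylation. No stereocentre is formed, so no controlling element is needed. Activation by one ester carbonyl is modest, but the two methoxy groups meta to the reacting carbon withdraw inductively and the para methoxy, wedged between two neighbours, is twisted out of conjugation, so with intramolecular delivery the closure should proceed at moderate temperature. Fluoride rather than the methoxy group on the other ortho carbon should be displaced, because fluorine stabilises the addition transition state far better. The selectivity needed is arylation of O-2 and not O-1 of ring F; it is secured because O-3 is methylated, O-1 is acylated, and the di-ortho-substituted aroyl group is shielded against transfer to the neighbouring phenoxide.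

Step 8
Reactants: 12 8-bromo-1,2,3,6-tetramethoxy-11H-dibenzo[b,e][1,4]dioxepin-11-one
Product: 14 5-bromo-3-methoxy-2-(3,4,5-trimethoxyphenoxy)phenol, via hydroxy acid 13 (not isolated)
Conditions: NaOH, H2O–dioxane, 50 °C; then aq. HCl to pH 1, 90 °C
Reagents that add atoms: none
Why: Saponification of the aryl ester returns the O-1 hydroxyl of ring F and the carboxylate of 13; on acidification and warming the acid, with oxygen donors on both ortho carbons and the para carbon, is protonated at the ipso carbon and loses CO2 (acid-promoted protodecarboxylation), leaving hydrogen on C-2 of ring G.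

Step 9
Reactants: 14 5-bromo-3-methoxy-2-(3,4,5-trimethoxyphenoxy)phenol
Product: 15 5-bromo-1,3-dimethoxy-2-(3,4,5-trimethoxyphenoxy)benzene
Conditions: MeI, K2CO3, acetone, 50 °C
Reagents that add atoms: iodomethane CI
Why: Williamson methylation removes the one hydroxyl that would compete in the later copper coupling; ring F of 15 becomes symmetric, which should make it easy to confirm that arylation took place on the central oxygen.

Step 10
Reactants: 3 6-fluoro-2,3,4-trimethoxybenzaldehyde; 16 4-bromo-2,6-dimethoxyphenol
Product: 17 6-(4-bromo-2,6-dimethoxyphenoxy)-2,3,4-trimethoxybenzaldehyde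
Conditions: K2CO3, DMSO, 110 °C, argon
Reagents that add atoms: none
Why: Nucleophilic aromatic substitution of an ortho-fluorobenzaldehyde by a phenoxide; the formyl group activates the fluorinated carbon, and the bromide of 16 sits on the anionic, unactivated ring and is inert. This sets the ether from C-2 of ring B to C-1 of ring C (and, on second use, from C-2 of ring D to C-1 of ring E) with the formyl group where the oxygen on C-6 of ring C or ring E is needed.

Step 11
Reactants: 18 2,4,6-trimethoxyphenol; 17 6-(4-bromo-2,6-dimethoxyphenoxy)-2,3,4-trimethoxybenzaldehyde
Product: 19 6-[2,6-dimethoxy-4-(2,4,6-trimethoxyphenoxy)phenoxy]-2,3,4-trimethoxybenzaldehyde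
Conditions: CuI (10 mol %), picolinic acid (20 mol %), K3PO4, DMSO, 90 °C, argon
Reagents that add atoms: none
Why: Ullmann diaryl ether synthesis catalysed by monovalent copper with picolinic acid as ligand, a system suited to di-ortho-substituted phenols; the bromide of 17 has two ortho hydrogens and the non-enolisable aldehyde is a spectator under phosphate base.

Step 12
Reactants: 19 6-[2,6-dimethoxy-4-(2,4,6-trimethoxyphenoxy)phenoxy]-2,3,4-trimethoxybenzaldehyde
Product: 21 6-[2,6-dimethoxy-4-(2,4,6-trimethoxyphenoxy)phenoxy]-2,3,4-trimethoxyphenol, via formate 20 (not isolated)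
Conditions: mCPBA (1.1 equiv), CH2Cl2, 0 °C to rt; then K2CO3 (cat.), MeOH, rt, argon
Reagents that add atoms: 3-chloroperoxybenzoic acid (mCPBA) OOC(=O)c1cccc(Cl)c1
Why: Baeyer–Villiger oxidation; the formyl group stands on a ring with oxygen donors on both ortho carbons and the para carbon, so aryl migration to formate 20 should dominate, and methanolysis frees the hydroxyl on C-6 of ring C.

Step 13
Reactants: 21 6-[2,6-dimethoxy-4-(2,4,6-trimethoxyphenoxy)phenoxy]-2,3,4-trimethoxyphenol; 17 6-(4-bromo-2,6-dimethoxyphenoxy)-2,3,4-trimethoxybenzaldehyde
Product: 22 6-(4-{6-[2,6-dimethoxy-4-(2,4,6-trimethoxyphenoxy)phenoxy]-2,3,4-trimethoxyphenoxy}-2,6-dimethoxyphenoxy)-2,3,4-trimethoxybenzaldehyde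
Conditions: CuI (20 mol %), picolinic acid (40 mol %), K3PO4, DMSO, 100 °C, argon
Reagents that add atoms: none
Why: Second Ullmann etherification with the same bromide; the phenol of 21 is flanked by an aryloxy and a methoxy group and is comparable in hindrance to 18, and it forms the ether from C-6 of ring C to C-5 of ring D.

Step 14
Reactants: 22 6-(4-{6-[2,6-dimethoxy-4-(2,4,6-trimethoxyphenoxy)phenoxy]-2,3,4-trimethoxyphenoxy}-2,6-dimethoxyphenoxy)-2,3,4-trimethoxybenzaldehyde
Product: 24 6-(4-{6-[2,6-dimethoxy-4-(2,4,6-trimethoxyphenoxy)phenoxy]-2,3,4-trimethoxyphenoxy}-2,6-dimethoxyphenoxy)-2,3,4-trimethoxyphenol, via formate 23 (not isolated)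
Conditions: mCPBA (1.1 equiv), CH2Cl2, 0 °C to rt; then K2CO3 (cat.), MeOH, rt, argon
Reagents that add atoms: 3-chloroperoxybenzoic acid (mCPBA) OOC(=O)c1cccc(Cl)c1
Why: Baeyer–Villiger oxidation as in step 12, on a formyl group in the same electronic environment; it delivers the hydroxyl on C-6 of ring E next to the ether that joins rings D and E.

Step 15
Reactants: 24 6-(4-{6-[2,6-dimethoxy-4-(2,4,6-trimethoxyphenoxy)phenoxy]-2,3,4-trimethoxyphenoxy}-2,6-dimethoxyphenoxy)-2,3,4-trimethoxyphenol; 15 5-bromo-1,3-dimethoxy-2-(3,4,5-trimethoxyphenoxy)benzene
Product: 25 octadeca-O-methyl ether of the target (all eighteen hydroxyls of rings A to G as methoxy groups)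
Conditions: CuI (20 mol %), picolinic acid (40 mol %), K3PO4, DMSO, 100 °C, argon
Reagents that add atoms: none
Why: Third Ullmann etherification, forming the ether from C-6 of ring E to C-5 of ring F; the bromide of 15 is unhindered on both sides and neither partner carries a second halide or a second hydroxyl.

Step 16
Reactants: 25 octadeca-O-methyl ether of the target
Product: 26 CNP0292517.0, the heptameric polyphenol with eighteen free hydroxyls
Conditions: BBr3 (excess), CH2Cl2, −78 °C to rt, argon; then H2O, 0 °C
Reagents that add atoms: none
Why: Lewis acid-mediated cleavage of aryl methyl ethers; BBr3 coordinates each methoxy oxygen and bromide attacks the methyl carbon, whereas the aryl–O–aryl bonds offer no alkyl carbon and persist, and hydrolysis of the aryl borates frees the hydroxyls.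

## Compound list

1 | 5-fluoro-1,2,3-trimethoxybenzene | COc1cc(F)cc(OC)c1OC | starting material
2 | (6-fluoro-2,3,4-trimethoxyphenyl)lithium | [Li]c1c(F)cc(OC)c(OC)c1OC | intermediate
3 | 6-fluoro-2,3,4-trimethoxybenzaldehyde | COc1cc(F)c(C=O)c(OC)c1OC | intermediate
4 | 6-fluoro-2,3,4-trimethoxybenzoic acid | COc1cc(F)c(C(=O)O)c(OC)c1OC | intermediate
5 | 5-bromo-2-hydroxy-3-methoxybenzaldehyde | COc1cc(Br)cc(C=O)c1O | starting material
6 | 5-bromo-3-methoxy-2-[(4-methoxybenzyl)oxy]benzaldehyde | COc1ccc(COc2c(C=O)cc(Br)cc2OC)cc1 | intermediate
7 | 5-bromo-3-methoxy-2-[(4-methoxybenzyl)oxy]phenyl formate | COc1ccc(COc2c(OC=O)cc(Br)cc2OC)cc1 | intermediate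
8 | 5-bromo-3-methoxy-2-[(4-methoxybenzyl)oxy]phenol | COc1ccc(COc2c(O)cc(Br)cc2OC)cc1 | intermediate
9 | 6-fluoro-2,3,4-trimethoxybenzoyl chloride | COc1cc(F)c(C(=O)Cl)c(OC)c1OC | intermediate
10 | 5-bromo-3-methoxy-2-[(4-methoxybenzyl)oxy]phenyl 6-fluoro-2,3,4-trimethoxybenzoate | COc1ccc(COc2c(OC(=O)c3c(F)cc(OC)c(OC)c3OC)cc(Br)cc2OC)cc1 | intermediate
11 | 5-bromo-2-hydroxy-3-methoxyphenyl 6-fluoro-2,3,4-trimethoxybenzoate | COc1cc(F)c(C(=O)Oc2cc(Br)cc(OC)c2O)c(OC)c1OC | intermediate
12 | 8-bromo-1,2,3,6-tetramethoxy-11H-dibenzo[b,e][1,4]dioxepin-11-one | COc1cc2Oc3c(OC)cc(Br)cc3OC(=O)c2c(OC)c1OC | intermediate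
13 | 2-(4-bromo-2-hydroxy-6-methoxyphenoxy)-4,5,6-trimethoxybenzoic acid | COc1cc(Oc2c(O)cc(Br)cc2OC)c(C(=O)O)c(OC)c1OC | intermediate
14 | 5-bromo-3-methoxy-2-(3,4,5-trimethoxyphenoxy)phenol | COc1cc(Oc2c(O)cc(Br)cc2OC)cc(OC)c1OC | intermediate
15 | 5-bromo-1,3-dimethoxy-2-(3,4,5-trimethoxyphenoxy)benzene | COc1cc(Oc2c(OC)cc(Br)cc2OC)cc(OC)c1OC | intermediate
16 | 4-bromo-2,6-dimethoxyphenol | COc1cc(Br)cc(OC)c1O | starting material
17 | 6-(4-bromo-2,6-dimethoxyphenoxy)-2,3,4-trimethoxybenzaldehyde | COc1cc(Oc2c(OC)cc(Br)cc2OC)c(C=O)c(OC)c1OC | intermediate
18 | 2,4,6-trimethoxyphenol | COc1cc(OC)c(O)c(OC)c1 | starting material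
19 | 6-[2,6-dimethoxy-4-(2,4,6-trimethoxyphenoxy)phenoxy]-2,3,4-trimethoxybenzaldehyde | COc1cc(OC)c(Oc2cc(OC)c(Oc3cc(OC)c(OC)c(OC)c3C=O)c(OC)c2)c(OC)c1 | intermediate
20 | 6-[2,6-dimethoxy-4-(2,4,6-trimethoxyphenoxy)phenoxy]-2,3,4-trimethoxyphenyl formate | COc1cc(OC)c(Oc2cc(OC)c(Oc3cc(OC)c(OC)c(OC)c3OC=O)c(OC)c2)c(OC)c1 | intermediate
21 | 6-[2,6-dimethoxy-4-(2,4,6-trimethoxyphenoxy)phenoxy]-2,3,4-trimethoxyphenol | COc1cc(OC)c(Oc2cc(OC)c(Oc3cc(OC)c(OC)c(OC)c3O)c(OC)c2)c(OC)c1 | intermediate
22 | 6-(4-{6-[2,6-dimethoxy-4-(2,4,6-trimethoxyphenoxy)phenoxy]-2,3,4-trimethoxyphenoxy}-2,6-dimethoxyphenoxy)-2,3,4-trimethoxybenzaldehyde | COc1cc(OC)c(Oc2cc(OC)c(Oc3cc(OC)c(OC)c(OC)c3Oc3cc(OC)c(Oc4cc(OC)c(OC)c(OC)c4C=O)c(OC)c3)c(OC)c2)c(OC)c1 | intermediate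
23 | 6-(4-{6-[2,6-dimethoxy-4-(2,4,6-trimethoxyphenoxy)phenoxy]-2,3,4-trimethoxyphenoxy}-2,6-dimethoxyphenoxy)-2,3,4-trimethoxyphenyl formate | COc1cc(OC)c(Oc2cc(OC)c(Oc3cc(OC)c(OC)c(OC)c3Oc3cc(OC)c(Oc4cc(OC)c(OC)c(OC)c4OC=O)c(OC)c3)c(OC)c2)c(OC)c1 | intermediate
24 | 6-(4-{6-[2,6-dimethoxy-4-(2,4,6-trimethoxyphenoxy)phenoxy]-2,3,4-trimethoxyphenoxy}-2,6-dimethoxyphenoxy)-2,3,4-trimethoxyphenol | COc1cc(OC)c(Oc2cc(OC)c(Oc3cc(OC)c(OC)c(OC)c3Oc3cc(OC)c(Oc4cc(OC)c(OC)c(OC)c4O)c(OC)c3)c(OC)c2)c(OC)c1 | intermediate
25 | octadeca-O-methyl ether of the target (rings A to G, every hydroxyl as methoxy) | COc1cc(OC)c(Oc2cc(OC)c(Oc3cc(OC)c(OC)c(OC)c3Oc3cc(OC)c(Oc4cc(OC)c(OC)c(OC)c4Oc4cc(OC)c(Oc5cc(OC)c(OC)c(OC)c5)c(OC)c4)c(OC)c3)c(OC)c2)c(OC)c1 | intermediate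
26 | CNP0292517.0 (heptameric aryl ether polyphenol, rings A to G, eighteen hydroxyls) | Oc1cc(O)c(Oc2cc(O)c(Oc3cc(O)c(O)c(O)c3Oc3cc(O)c(Oc4cc(O)c(O)c(O)c4Oc4cc(O)c(Oc5cc(O)c(O)c(O)c5)c(O)c4)c(O)c3)c(O)c2)c(O)c1 | target

## Step count and least certain steps

Total: 16 steps. Longest linear sequence: 9 steps (steps 1, 2, 5 to 9, 15 and 16 from 1; equally steps 3 to 9, 15 and 16 from 5). The ring A to ring E arm (steps 1 and 10 to 14) joins at step 15.

Step 7 (key step). The aroyl group may migrate from O-1 to O-2 of ring F through a five-membered tetrahedral intermediate before the slower ring closure, so that the O-1 phenoxide closes the ring and the ether ends on the wrong oxygen. The ester may also be cleaved by adventitious hydroxide. Both follow from the fact that the reacting carbon is activated by a single carbonyl group. Fallback: it sets out from 16, which is coupled with 5-iodo-1,2,3-trimethoxybenzene F1 in an intermolecular Ullmann etherification (CuI, picolinic acid, K3PO4, DMSO, 80 °C). The iodide should react ahead of the bromide on the phenoxide ring, and the product is 15, where the route is rejoined. This gives up the tether and accepts a hindered intermolecular coupling in its place.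

Step 10. The addition of a phenoxide flanked by two methoxy groups to a ring that carries three methoxy donors may be slow, and prolonged heating may then degrade the aldehyde or lead to demethylation by the phenoxide. Fallback: it sets out from 15, which is formylated under Rieche conditions (Cl2CHOMe, TiCl4, CH2Cl2, −40 to 0 °C). Electrophilic substitution should take place on the trimethoxyphenoxy ring, ortho to the aryloxy group and ortho and para to methoxy groups, in preference to the brominated ring. The product is 17, where the route is rejoined; the fallback makes no new compound (F0).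

Step 15 (the same concern applies in lesser degree to steps 11 and 13). Carbon–oxygen bond formation at the congested oxygen on C-6 of ring E of a large, very electron-rich phenoxide may be slow, so that hydrodebromination of 15 and oxidative degradation of the phenoxide compete. Fallback: it sets out from 15, which is converted by bromine–lithium exchange and borylation (n-BuLi, THF, −78 °C; B(OiPr)3; aq. HCl) into [3,5-dimethoxy-4-(3,4,5-trimethoxyphenoxy)phenyl]boronic acid F2. Chan–Lam coupling of F2 with 24 (Cu(OAc)2, pyridine, 4 Å molecular sieves, CH2Cl2, dry air, rt) then gives 25, where the route is rejoined. This runs at room temperature through a different copper mechanism (transmetalation from boron, no oxidative addition to a halide).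

Step 16. Cleavage of eighteen ethers may stop short as partly cleaved aryl borates precipitate. The hydrogen bromide formed may break the ether at the phloroglucinol-type ring A. The free polyphenol may oxidise during isolation. Fallback: it sets out from 25. After the BBr3 treatment and removal of volatiles the crude phenol is not isolated but acetylated in the same flask (Ac2O, pyridine, rt) to the octadecaacetate F3. F3 is stable to air and can be purified on silica, and under-cleaved material can be separated and resubmitted. Acid-catalysed methanolysis (AcCl (cat.), MeOH, 0 °C to rt, argon) then releases 26 without any phenoxide being formed.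

## Further compounds

F1 | step 7 | 5-iodo-1,2,3-trimethoxybenzene | COc1cc(I)cc(OC)c1OC
F0 | step 10 | none | none
F2 | step 15 | [3,5-dimethoxy-4-(3,4,5-trimethoxyphenoxy)phenyl]boronic acid | COc1cc(Oc2c(OC)cc(B(O)O)cc2OC)cc(OC)c1OC
F3 | step 16 | octadecaacetate of 26 | CC(=O)Oc1cc(OC(C)=O)c(Oc2cc(OC(C)=O)c(Oc3cc(OC(C)=O)c(OC(C)=O)c(OC(C)=O)c3Oc3cc(OC(C)=O)c(Oc4cc(OC(C)=O)c(OC(C)=O)c(OC(C)=O)c4Oc4cc(OC(C)=O)c(Oc5cc(OC(C)=O)c(OC(C)=O)c(OC(C)=O)c5)c(OC(C)=O)c4)c(OC(C)=O)c3)c(OC(C)=O)c2)c(OC(C)=O)c1
A1 | alternative 1 | hexabenzyl dodecaformate heptamer | C(c9ccccc9)Oc1cc(OC=O)c(Oc2cc(OC=O)c(Oc3cc(OC=O)c(OCc8ccccc8)c(OC=O)c3Oc3cc(OC=O)c(Oc4cc(OC=O)c(OCc7ccccc7)c(OC=O)c4Oc4cc(OC=O)c(Oc5cc(OCc6ccccc6)c(OCc6ccccc6)c(OCc6ccccc6)c5)c(OC=O)c4)c(OC=O)c3)c(OC=O)c2)c(OC=O)c1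
A2 | alternative 1 | hexabenzyl dodecaaldehyde heptamer | C(c9ccccc9)Oc1cc(C=O)c(Oc2cc(C=O)c(Oc3cc(C=O)c(OCc8ccccc8)c(C=O)c3Oc3cc(C=O)c(Oc4cc(C=O)c(OCc7ccccc7)c(C=O)c4Oc4cc(C=O)c(Oc5cc(OCc6ccccc6)c(OCc6ccccc6)c(OCc6ccccc6)c5)c(C=O)c4)c(C=O)c3)c(C=O)c2)c(C=O)c1
A3 | alternative 2 | ring B–ring C hydroquinone (2,5-dihydroxy-3,4-diisopropoxyphenyl ether of 2,6-dimethoxy-4-(triisopropylsilyloxy)phenol) | CC(C)Oc1c(O)cc(Oc2c(OC)cc(O[Si](C(C)C)(C(C)C)C(C)C)cc2OC)c(O)c1OC(C)C
A4 | alternative 2 | 4-hydroxy-2,3-diisopropoxy-4-{1-[2,6-dimethoxy-4-(triisopropylsilyloxy)phenoxy]vinyl}cyclobut-2-en-1-one (racemic) | CC(C)OC1=C(OC(C)C)C(O)(C(=C)Oc2c(OC)cc(O[Si](C(C)C)(C(C)C)C(C)C)cc2OC)C1=O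
A5 | alternative 2 | diisopropyl squarate | CC(C)OC1=C(OC(C)C)C(=O)C1=O
A6 | alternative 3 | octadeca-O-methyl heptamer (identical with 25) | COc1cc(OC)c(Oc2cc(OC)c(Oc3cc(OC)c(OC)c(OC)c3Oc3cc(OC)c(Oc4cc(OC)c(OC)c(OC)c4Oc4cc(OC)c(Oc5cc(OC)c(OC)c(OC)c5)c(OC)c4)c(OC)c3)c(OC)c2)c(OC)c1
A7 | alternative 3 | [CpRu(η6-2,5-dichloro-1,3-dimethoxybenzene)]PF6, written as its components | COc1cc(Cl)cc(OC)c1Cl.[CH-]1C=CC=C1.[Ru+2].F[P-](F)(F)(F)(F)F
A8 | alternative 3 | 2-[3,5-dimethoxy-4-(3,4,5-trimethoxyphenoxy)phenoxy]-3,4,5-trimethoxyphenol (ring E–ring F–ring G trimer phenol) | COc1cc(O)c(Oc2cc(OC)c(Oc3cc(OC)c(OC)c(OC)c3)c(OC)c2)c(OC)c1OC
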